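**Plan**
- Cuts: the amide C–N bond; the ring C2–C(alkenyl) bond; the alkenyl C–Cl bond (traced back to C–B); the C5–C6 bond of the acyl chain (alkynide + epoxide); and, inside the cyclohexenone, the C1–C2 and C2–C3 bonds, so that C2 leaves as a one-carbon unit.
- Feature used: in the cyclohexenone, C1(=O) lies between the tetrasubstituted C2=C3 olefin (side chain on C2, methyl on C3) and the C6 methine. Without C2, the atoms C1, C3, C4, C5, C6 are the silyl enol ether of 2,5-dimethylcyclopentanone, whose C=C bond can take up C2 as dibromocarbene and open to the 2-bromocyclohex-2-enone.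
- Forward order: cyclopentanone → (2S,5S)-2,5-dimethylcyclopentanone → silyl enol ether → ring expansion to the six-membered bromoenone. Separately: epoxide + pentynoic acid → methoxy acid → N-propargyl amide → syn borylstannylation. Then Stille union and chlorodeboronation.
- Stereochemistry: ring C6 from double RAMP-hydrazone methylation (the trans ketone is C2-symmetric, so either enolization gives the same enol ether); it is a spectator afterwards. C7 comes from hydrolytic kinetic resolution of 2-pentyloxirane. The 4E olefin comes from dissolving-metal reduction of an alkyne. The E chloroalkene comes from syn B/Sn addition to the alkyne followed by two retentive substitutions.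

Key step: step 11

Remark on the chemistry: CIP analysis of the target gives 7S and 4E in the acyl chain, 2E for the chloroalkene and S for the ring methine (C6 of the enone, locant 5 in the amide name); the route is planned for these.

**Step 1**
Reactants: 1 rac-2-pentyloxirane
Product: 2 (S)-2-pentyloxirane
Conditions: (S,S)-(salen)Co(OAc) [salen = N,N'-bis(3,5-di-tert-butylsalicylidene)cyclohexane-1,2-diaminate] (0.5 mol%), H2O (0.55 equiv), THF, 0 °C to rt; distillation
Reagents that add atoms: none
Why: Hydrolytic kinetic resolution: the S,S salen acetate of trivalent cobalt should hydrate the R epoxide far faster than the S epoxide, so unreacted 2 is recovered with the configuration that becomes C7; the stereocentre is selected, not made.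

**Step 2**
Reactants: 2 (S)-2-pentyloxirane; 3 pent-4-ynoic acid
Product: 4 (7S)-7-hydroxydodec-4-ynoic acid
Conditions: 3 (1.5 equiv), n-BuLi (3.0 equiv), THF/HMPA, −78 to 0 °C; then 2, 0 °C to rt; aq. HCl
Reagents that add atoms: none
Why: SN2 opening of the terminal epoxide at its CH2 group by the lithium acetylide of dilithiated 3 (alkynide alkylation) builds the whole C12 chain and leaves the C–O stereocentre untouched.

**Step 3**
Reactants: 4 (7S)-7-hydroxydodec-4-ynoic acid
Product: 5 (4E,7S)-7-hydroxydodec-4-enoic acid
Conditions: Na, NH3(l)/THF, −33 °C; NH4Cl; aq. HCl to pH 3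
Reagents that add atoms: none
Why: Dissolving-metal (Birch-type) reduction of the internal alkyne runs through the more stable trans alkenyl radical and anion and should give the 4E olefin, while the carboxylate and alkoxide are inert to sodium in ammonia.

**Step 4**
Reactants: 5 (4E,7S)-7-hydroxydodec-4-enoic acid
Product: 7 (4E,7S)-7-methoxydodec-4-enoic acid, via methyl ester 6 (not isolated)
Conditions: NaH, MeI, THF/DMF, 0 °C to rt; then LiOH, H2O/MeOH, rt; aq. HCl
Reagents that add atoms: iodomethane, CI; lithium hydroxide, [Li+].[OH-]
Why: Williamson O-methylation of the secondary alkoxide, with saponification of the methyl ester 6 formed alongside, converges on the methoxy acid without touching C7 or the olefin.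

**Step 5**
Reactants: 7 (4E,7S)-7-methoxydodec-4-enoic acid; 8 prop-2-yn-1-amine
Product: 9 (4E,7S)-7-methoxy-N-(prop-2-yn-1-yl)dodec-4-enamide
Conditions: EDC·HCl, HOBt, iPr2NEt, CH2Cl2, 0 °C to rt
Reagents that add atoms: none
Why: Carbodiimide/HOBt amide coupling of an unhindered acid with a primary amine; no stereocentre is at risk.

**Step 6**
Reactants: 9 (4E,7S)-7-methoxy-N-(prop-2-yn-1-yl)dodec-4-enamide
Product: 10 (4E,7S)-7-methoxy-N-[(2Z)-3-(4,4,5,5-tetramethyl-1,3,2-dioxaborolan-2-yl)-2-(tributylstannyl)prop-2-en-1-yl]dodec-4-enamide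
Conditions: B2pin2 (1.3 equiv), Bu3SnOMe (1.3 equiv), Cu(OAc)2 (5 mol%), PCy3 (12 mol%), toluene, 50 °C
Reagents that add atoms: bis(pinacolato)diboron, CC1(C)OB(OC1(C)C)B1OC(C)(C)C(C)(C)O1; tributyltin methoxide, CCCC[Sn](CCCC)(CCCC)OC
Why: Copper-catalysed three-component borylstannylation: a copper boryl adds syn across the terminal alkyne with boron on the terminal carbon, and the internal alkenylcopper is stannylated by Bu3SnOMe with retention, so B and Sn end cis (2Z) and the later chloroalkene geometry is fixed here.

**Step 7**
Reactants: 11 cyclopentanone; 12 RAMP, (R)-1-amino-2-(methoxymethyl)pyrrolidine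
Product: 13 (2R)-N-cyclopentylidene-2-(methoxymethyl)pyrrolidin-1-amine
Conditions: cyclohexane, reflux, water separator
Reagents that add atoms: none
Why: Condensation of the ketone with the hydrazine auxiliary should go to completion on removal of water (hydrazone formation).

**Step 8**
Reactants: 13 (2R)-N-cyclopentylidene-2-(methoxymethyl)pyrrolidin-1-amine
Product: 15 (2R)-N-[(2S,5S)-2,5-dimethylcyclopentylidene]-2-(methoxymethyl)pyrrolidin-1-amine, via monomethyl hydrazone 14 (not isolated)
Conditions: LiN(iPr)2, THF, 0 °C; MeI, −100 °C to rt; then LiN(iPr)2, 0 °C; MeI, −100 °C to rt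
Reagents that add atoms: iodomethane, CI
Why: Enders RAMP-hydrazone alkylation run twice: each methoxy-chelated lithium azaenolate is methylated from the face set by the auxiliary (RAMP gives S at the α-carbon), and since the second deprotonation takes the remaining α-CH2 the two methyl groups should end trans, i.e. 2S,5S.

**Step 9**
Reactants: 15 (2R)-N-[(2S,5S)-2,5-dimethylcyclopentylidene]-2-(methoxymethyl)pyrrolidin-1-amine
Product: 16 (2S,5S)-2,5-dimethylcyclopentan-1-one
Conditions: sat. aq. oxalic acid, pentane, rt
Reagents that add atoms: water, O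
Why: Two-phase oxalic acid hydrolysis of the hydrazone is mild enough to release the α-branched ketone without epimerization and returns the auxiliary to the aqueous phase.

**Step 10**
Reactants: 16 (2S,5S)-2,5-dimethylcyclopentan-1-one
Product: 17 trimethyl{[(5S)-2,5-dimethylcyclopent-1-en-1-yl]oxy}silane
Conditions: LiN(iPr)2, Me3SiCl (present from the start), THF, −78 °C; Et3N; pentane
Reagents that add atoms: chlorotrimethylsilane, C[Si](C)(C)Cl
Why: Kinetic deprotonation with in situ silylation (internal quench) forms the silyl enol ether before any enolate–ketone proton exchange, and because the two α-hydrogens of C2-symmetric 16 are homotopic a single enantiomer with the untouched S centre should result.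

**Step 11**
Reactants: 17 trimethyl{[(5S)-2,5-dimethylcyclopent-1-en-1-yl]oxy}silane
Product: 19 (6S)-2-bromo-3,6-dimethylcyclohex-2-en-1-one, via dibromocyclopropane 18 (not isolated)
Conditions: CHBr3 (2.5 equiv), KOtBu (2.0 equiv, in portions), pentane, −30 to 0 °C; cold aq. NaHCO3
Reagents that add atoms: bromoform, BrC(Br)Br
Why: Singlet dibromocarbene, made from bromoform by α-elimination, adds in a concerted [2+1] cheletropic step to the electron-rich tetrasubstituted enol ether bond of 17; the 1-siloxy-6,6-dibromobicyclo[3.1.0]hexane 18 then undergoes oxygen-assisted disrotatory electrocyclic opening of its central C1–C5 bond with loss of the endo bromide, and the siloxyallyl cation collapses to the enone by loss of the silyl group. The closest known reaction type is the dihalocarbene ring expansion of 1-siloxycyclopentenes to 2-halocyclohex-2-enones. The only ring closed is the transient cyclopropane (carbene cycloaddition); the six-membered ring is not closed end to end but arises when the bond shared by the two small rings breaks, so the five-membered ring grows by the carbene carbon, which becomes C2 and keeps the exo bromine as the handle for the side chain. No new stereocentre survives in 19, because both cyclopropane carbons become sp2, so the face of carbene attack is irrelevant and C6 is a spectator. Regiochemistry is fixed by the substrate: the enol ether is the only nucleophilic alkene, the oxygen lone pair dictates which bond opens, C=O appears at the former siloxy carbon and the methyl-bearing carbon becomes C3. The selectivity needed is retention of the C6–H configuration against base, which is secured by keeping bromoform (far more acidic than the α'-H of 19) in excess over KOtBu in pentane at low temperature and by the cold buffered quench.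

**Step 12**
Reactants: 19 (6S)-2-bromo-3,6-dimethylcyclohex-2-en-1-one; 10 (4E,7S)-7-methoxy-N-[(2Z)-3-(4,4,5,5-tetramethyl-1,3,2-dioxaborolan-2-yl)-2-(tributylstannyl)prop-2-en-1-yl]dodec-4-enamide
Product: 20 (4E,7S)-N-[(2E)-2-[(5S)-2,5-dimethyl-6-oxocyclohex-1-en-1-yl]-3-(4,4,5,5-tetramethyl-1,3,2-dioxaborolan-2-yl)prop-2-en-1-yl]-7-methoxydodec-4-enamide
Conditions: Pd(PPh3)4 (10 mol%), CuCl, LiCl, DMSO, 60 °C, degassed
Reagents that add atoms: none
Why: CuCl/LiCl-accelerated Stille coupling: zerovalent palladium inserts into the activated C2–Br bond of the α-bromoenone, the alkenyl group passes from tin via copper to palladium with retention and reductive elimination places the ring cis to boron; the boronate is inert without base and the neutral medium leaves C6 untouched.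

**Step 13**
Reactants: 20 (4E,7S)-N-[(2E)-2-[(5S)-2,5-dimethyl-6-oxocyclohex-1-en-1-yl]-3-(4,4,5,5-tetramethyl-1,3,2-dioxaborolan-2-yl)prop-2-en-1-yl]-7-methoxydodec-4-enamide
Product: 21 (4E,7S)-N-[(2E)-3-chloro-2-[(5S)-2,5-dimethyl-6-oxocyclohex-1-en-1-yl]prop-2-en-1-yl]-7-methoxydodec-4-enamide (target)
Conditions: CuCl2·2H2O (3 equiv), MeOH/THF/H2O, 50 °C
Reagents that add atoms: copper dichloride (as dihydrate), Cl[Cu]Cl
Why: Copper-mediated chlorodeboronation of an alkenyl pinacol boronate (boron-to-copper transfer, then C–Cl reductive elimination) occurs with retention, so chlorine should end cis to the ring and trans to CH2N (2E), and the weakly acidic medium at 50 °C should be too mild to enolize C6.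

**Compound list**
1 | rac-2-pentyloxirane (1,2-epoxyheptane) | CCCCCC1CO1 | starting material
2 | (S)-2-pentyloxirane | CCCCC[C@H]1CO1 | intermediate
3 | pent-4-ynoic acid | C#CCCC(=O)O | starting material
4 | (7S)-7-hydroxydodec-4-ynoic acid | CCCCC[C@@H](CC#CCCC(=O)O)O | intermediate
5 | (4E,7S)-7-hydroxydodec-4-enoic acid | CCCCC[C@@H](C/C=C/CCC(=O)O)O | intermediate
6 | methyl (4E,7S)-7-methoxydodec-4-enoate | CCCCC[C@@H](C/C=C/CCC(=O)OC)OC | intermediate
7 | (4E,7S)-7-methoxydodec-4-enoic acid | CCCCC[C@@H](C/C=C/CCC(=O)O)OC | intermediate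
8 | prop-2-yn-1-amine (propargylamine) | C#CCN | starting material
9 | (4E,7S)-7-methoxy-N-(prop-2-yn-1-yl)dodec-4-enamide | CCCCC[C@@H](C/C=C/CCC(=O)NCC#C)OC | intermediate
10 | (4E,7S)-7-methoxy-N-[(2Z)-3-(4,4,5,5-tetramethyl-1,3,2-dioxaborolan-2-yl)-2-(tributylstannyl)prop-2-en-1-yl]dodec-4-enamide | CCCCC[C@@H](C/C=C/CCC(=O)NC/C(=C/B1OC(C)(C)C(C)(C)O1)[Sn](CCCC)(CCCC)CCCC)OC | intermediate
11 | cyclopentanone | O=C1CCCC1 | starting material
12 | RAMP, (R)-1-amino-2-(methoxymethyl)pyrrolidine | COC[C@H]1CCCN1N | starting material
13 | (2R)-N-cyclopentylidene-2-(methoxymethyl)pyrrolidin-1-amine | COC[C@H]1CCCN1N=C1CCCC1 | intermediate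
14 | (2R)-2-(methoxymethyl)-N-[(2S)-2-methylcyclopentylidene]pyrrolidin-1-amine | COC[C@H]1CCCN1N=C1CCC[C@@H]1C | intermediate
15 | (2R)-N-[(2S,5S)-2,5-dimethylcyclopentylidene]-2-(methoxymethyl)pyrrolidin-1-amine | COC[C@H]1CCCN1N=C1[C@@H](C)CC[C@@H]1C | intermediate
16 | (2S,5S)-2,5-dimethylcyclopentan-1-one | C[C@H]1CC[C@H](C)C1=O | intermediate
17 | trimethyl{[(5S)-2,5-dimethylcyclopent-1-en-1-yl]oxy}silane | C[C@H]1CCC(C)=C1O[Si](C)(C)C | intermediate
18 | (2S)-6,6-dibromo-2,5-dimethyl-1-(trimethylsilyloxy)bicyclo[3.1.0]hexane (bridgehead configurations not defined) | C[C@H]1CCC2(C)C(Br)(Br)C12O[Si](C)(C)C | intermediate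
19 | (6S)-2-bromo-3,6-dimethylcyclohex-2-en-1-one | C[C@H]1CCC(C)=C(Br)C1=O | intermediate
20 | (4E,7S)-N-[(2E)-2-[(5S)-2,5-dimethyl-6-oxocyclohex-1-en-1-yl]-3-(4,4,5,5-tetramethyl-1,3,2-dioxaborolan-2-yl)prop-2-en-1-yl]-7-methoxydodec-4-enamide | CCCCC[C@@H](C/C=C/CCC(=O)NC/C(=C/B1OC(C)(C)C(C)(C)O1)C1=C(C)CC[C@H](C)C1=O)OC | intermediate
21 | (4E,7S)-N-[(2E)-3-chloro-2-[(5S)-2,5-dimethyl-6-oxocyclohex-1-en-1-yl]prop-2-en-1-yl]-7-methoxydodec-4-enamide | CCCCC[C@@H](C/C=C/CCC(=O)NC/C(=C/Cl)C1=C(C)CC[C@H](C)C1=O)OC | target

**Totals**
Total step count: 13. Longest linear sequence: 8 steps (steps 1–6, 12, 13); the ring branch (steps 7–11) joins at step 12.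

**Steps most likely to fail**

Step 12 (Stille union). The risk is slow tin-to-palladium transfer between two congested partners (a tetrasubstituted α-bromoenone and an α-branched stannane with a cis boryl group), so that protodestannylation or homocoupling outruns cross-coupling. The fallback leaves tin for boron and sets out from 9. Platinum-catalysed syn diboration with the unsymmetrical diboron (pin)B–B(dan) (Pt(dba)2, tris[3,5-bis(trifluoromethyl)phenyl]phosphine, toluene, 80 °C) should give the differentially protected diboryl alkene F1, with Bpin on the internal and B(dan) on the terminal carbon. Internal-selective Suzuki–Miyaura coupling of F1 with 19 (Pd(dppf)Cl2, K3PO4, dioxane/H2O, 50 °C, short reaction time to spare C6) should give the ring-coupled alkenyl-B(dan) compound F2. Exchange of the masked boron (aq. H2SO4/THF, then pinacol) comes back to the route at 20.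

Step 6 (borylstannylation). The risk is proton transfer from the amide N–H to the alkenylcopper intermediate (protoboration instead of stannylation) or incomplete regiocontrol. The fallback sets out from 9 and puts chlorine in before the union. Neutral, N–H-tolerant syn distannation (Me3Sn–SnMe3, Pd(PPh3)4, THF, 65 °C) should give the Z distannane F3. CuCl2 (2 equiv, THF, 0 °C) should replace only the terminal tin with retention, because the terminal carbon is the more accessible one, attack there places the developing charge on the more substituted carbon, and the product is deactivated by its cis chlorine; this gives the Z β-chloro alkenylstannane F4. Stille coupling of F4 with 19 under the conditions of step 12 comes back to the route at 21 and makes step 13 unnecessary.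

Step 11 (ring expansion). The risk is partial loss of the C6 configuration through alkoxide-mediated enolization of 19, or incomplete opening of the cyclopropane. The fallback sets out from 17 and expands the ring through a radical instead of a carbene adduct. Simmons–Smith cyclopropanation (Et2Zn, CH2I2, CH2Cl2, 0 °C) should give the siloxycyclopropane F5. Ito–Saegusa opening with FeCl3 in DMF (oxidation by trivalent iron, β-scission of the shared bond, chlorine transfer to the tertiary radical) should give the β-chloro ketone F6. NaOAc in MeOH at rt should eliminate HCl to the enone F7, and I2/pyridine in CH2Cl2 should give the α-iodoenone F8. F8 takes the place of 19 in the Stille coupling with 10 and comes back to the route at 20.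

**Further compounds**
F1 | step 12 | (4E,7S)-N-[(2E)-3-(2,3-dihydro-1H-naphtho[1,8-de][1,3,2]diazaborinin-2-yl)-2-(4,4,5,5-tetramethyl-1,3,2-dioxaborolan-2-yl)prop-2-en-1-yl]-7-methoxydodec-4-enamide | CCCCC[C@@H](C/C=C/CCC(=O)NC/C(=C/B1Nc2cccc3cccc(N1)c23)B1OC(C)(C)C(C)(C)O1)OC
F2 | step 12 | (4E,7S)-N-[(2E)-3-(2,3-dihydro-1H-naphtho[1,8-de][1,3,2]diazaborinin-2-yl)-2-[(5S)-2,5-dimethyl-6-oxocyclohex-1-en-1-yl]prop-2-en-1-yl]-7-methoxydodec-4-enamide | CCCCC[C@@H](C/C=C/CCC(=O)NC/C(=C/B1Nc2cccc3cccc(N1)c23)C1=C(C)CC[C@H](C)C1=O)OC
F3 | step 6 | (4E,7S)-N-[(2Z)-2,3-bis(trimethylstannyl)prop-2-en-1-yl]-7-methoxydodec-4-enamide | CCCCC[C@@H](C/C=C/CCC(=O)NC/C(=C/[Sn](C)(C)C)[Sn](C)(C)C)OC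
F4 | step 6 | (4E,7S)-N-[(2Z)-3-chloro-2-(trimethylstannyl)prop-2-en-1-yl]-7-methoxydodec-4-enamide | CCCCC[C@@H](C/C=C/CCC(=O)NC/C(=C/Cl)[Sn](C)(C)C)OC
F5 | step 11 | (2S)-2,5-dimethyl-1-(trimethylsilyloxy)bicyclo[3.1.0]hexane | C[C@H]1CCC2(C)CC12O[Si](C)(C)C
F6 | step 11 | (6S)-3-chloro-3,6-dimethylcyclohexan-1-one | C[C@H]1CCC(C)(Cl)CC1=O
F7 | step 11 | (6S)-3,6-dimethylcyclohex-2-en-1-one | C[C@H]1CCC(C)=CC1=O
F8 | step 11 | (6S)-2-iodo-3,6-dimethylcyclohex-2-en-1-one | C[C@H]1CCC(C)=C(I)C1=O
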